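**Retrosynthetic overview**
1. The B-ring dimethylpyran is cut at its O–CMe2 bond (retro-oxa-6π) to the ortho-quinone methide O=C4'–C3'=CH–CH=CMe2, then at C3'–CH back to 3-methylbut-2-enal and the free 4'-phenol of (2S)-6,8-diprenylnaringenin.
2. Enabling feature: the 2H-pyran ring O–C(Me)2–CH=CH–C3'=C4' is the valence tautomer of a 1-oxatriene, and ring A is fully substituted (C6 and C8 carry the prenyl groups, C4a/C8a are fusion carbons). C3'/C5' are therefore the only C–H positions ortho to a phenol, so the last step needs no protecting group, only a temporary boron tether ring that leaves in the same flask.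
3. The two prenyl groups come from a double Friedel–Crafts prenylation of (2S)-naringenin at C6 and C8; both monoprenyl regioisomers converge on the same product.
4. C2 is set by chalcone isomerase on naringenin chalcone, which is made by base ring-opening of racemic naringenin, so both enantiomers pass through one achiral compound.
5. Ring order: benzene rings A and B are bought; the pyranone ring is opened (step 1) and re-closed enantioselectively (step 2); the dimethylpyran ring is closed last (step 4).

Key step: step 4

Remark: commercial naringenin is treated as the racemate, so the route sets C2 itself with recombinant, purified chalcone isomerase; in 10 and 11 the 5- and 7-OH groups are drawn free although boron may esterify them reversibly until work-up.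

**Step 1**
Reactants: 1 (±)-naringenin
Product: 2 naringenin chalcone [(E)-3-(4-hydroxyphenyl)-1-(2,4,6-trihydroxyphenyl)prop-2-en-1-one]
Conditions: 50% aq. KOH, 100 °C, few min, N2; then ice/6 M HCl to pH 2, 0 °C; recrystallisation from acidified aq. EtOH
Reagents that add atoms: none
Why: Hydroxide-mediated retro-oxa-Michael (E1cB) ring opening through the C3 enolate gives the chalcone polyphenolate, whose delocalised 2'-oxyanion re-adds only slowly, and fast cold acidification traps the open (E)-chalcone below the pH at which it re-closes; the C2 centre is erased on purpose so that both enantiomers of 1 converge on one achiral compound.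

**Step 2**
Reactants: 2 naringenin chalcone
Product: 3 (2S)-naringenin
Conditions: chalcone isomerase (EC 5.5.1.6, recombinant type I enzyme, e.g. from Medicago sativa), 50 mM K-phosphate pH 6.8, DMSO (5% v/v), 20 °C, 2 fed in portions; then pH 5, EtOAc extraction
Reagents that add atoms: none
Why: Chalcone isomerase catalyses the 6-endo-trig intramolecular oxa-Michael addition of the 2'-phenolate to the enone of its native substrate in a chiral active site that exposes one face of the β-carbon, so the (2S)-flavanone should form far faster than the racemic background closure at this pH (the 2'- and 6'-OH groups are equivalent and give the same product).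

**Step 3**
Reactants: 3 (2S)-naringenin; 4 prenol (3-methylbut-2-en-1-ol, two equivalents incorporated)
Product: 7 (2S)-6,8-diprenylnaringenin, via (2S)-6-prenylnaringenin 5 (not isolated), via (2S)-8-prenylnaringenin 6 (not isolated)
Conditions: ZnCl2 (4 equiv), 4 (4 equiv, added in portions), EtOAc, 40 °C, N2
Reagents that add atoms: 3-methylbut-2-en-1-ol (4), CC(C)=CCO
Why: Zinc chloride-promoted Friedel–Crafts (nuclear) prenylation attacks the phloroglucinol-type A ring, by far the most nucleophilic arene, which has exactly two free positions (C6 and C8), so monoprenyl isomers 5 and 6 both converge on 7, while the base-free, weakly Lewis-acidic medium should leave C2 untouched (no new stereocentre).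

**Step 4**
Reactants: 7 (2S)-6,8-diprenylnaringenin; 8 prenal (3-methylbut-2-enal); 9 phenylboronic acid
Product: 12 (2S)-2-(2,2-dimethyl-2H-chromen-6-yl)-5,7-dihydroxy-6,8-bis(3-methylbut-2-enyl)chroman-4-one (target), via benzodioxaborin adduct 10 (not isolated), via ortho-quinone methide 11 (not isolated)
Conditions: 8 (3 equiv), PhB(OH)2 (9, 3 equiv), AcOH (cat.), toluene, reflux, Dean–Stark, N2; aqueous work-up
Reagents that add atoms: 3-methylbut-2-enal (8), CC(C)=CC=O
Why: Phenylboronic acid esterifies the 4'-OH of 7 and, as a boron template, delivers the coordinated aldehyde carbon of 8 to the ortho carbon C3' (ortho-specific aldol-type C–C bond formation) to give the 4-alkenyl-2-phenyl-4H-1,3,2-benzodioxaborin 10, which at reflux extrudes PhB=O in a retro-hetero-[4+2] step to the ortho-quinone methide 11. 11 is a 1-oxatriene (O=C4'–C3'=CH–CH=CMe2) and closes the 2H-pyran ring by a thermal disrotatory oxa-6π electrocyclisation that forms the O–CMe2 bond and restores the aromaticity of ring B, which should make the closure irreversible in practice. The closest known reaction type is the phenylboronic acid-mediated chromenylation (formal [3+3] annulation) of phenols with α,β-unsaturated aldehydes, established for para-substituted monohydric phenols and 3-methylbut-2-enal. No stereocentre is created (the new sp3 carbon carries two methyl groups and the carbinol centre of 10 is erased again), and C2 should keep its S configuration because the weakly acidic medium offers no base for the retro-oxa-Michael pathway. The step needs site selectivity among three phenols, and the substrate secures it: the template reaction requires a C–H ortho to the phenol, C6 and C8 carry the prenyl groups and C4a/C8a are fusion carbons, so the 5-OH and 7-OH can only form reversible boron esters, while C3' and C5' are equivalent by rotation of ring B. A second annulation is excluded because the phenol is consumed in the first closure, and the trisubstituted prenyl alkenes should be inert to catalytic acetic acid.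

**Compound list**
1 | (±)-naringenin, racemic 5,7-dihydroxy-2-(4-hydroxyphenyl)chroman-4-one | O=C1CC(c2ccc(O)cc2)Oc2cc(O)cc(O)c12 | starting material
2 | naringenin chalcone, (E)-3-(4-hydroxyphenyl)-1-(2,4,6-trihydroxyphenyl)prop-2-en-1-one | O=C(/C=C/c1ccc(O)cc1)c1c(O)cc(O)cc1O | intermediate
3 | (2S)-naringenin, (2S)-5,7-dihydroxy-2-(4-hydroxyphenyl)chroman-4-one | O=C1C[C@@H](c2ccc(O)cc2)Oc2cc(O)cc(O)c12 | intermediate
4 | prenol, 3-methylbut-2-en-1-ol | CC(C)=CCO | starting material
5 | (2S)-6-prenylnaringenin, (2S)-5,7-dihydroxy-2-(4-hydroxyphenyl)-6-(3-methylbut-2-enyl)chroman-4-one | CC(C)=CCc1c(O)cc2c(c1O)C(=O)C[C@@H](c1ccc(O)cc1)O2 | intermediate (not isolated)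
6 | (2S)-8-prenylnaringenin, (2S)-5,7-dihydroxy-2-(4-hydroxyphenyl)-8-(3-methylbut-2-enyl)chroman-4-one | Oc1cc(O)c(CC=C(C)C)c2c1C(=O)C[C@@H](c1ccc(O)cc1)O2 | intermediate (not isolated)
7 | (2S)-6,8-diprenylnaringenin, (2S)-5,7-dihydroxy-2-(4-hydroxyphenyl)-6,8-bis(3-methylbut-2-enyl)chroman-4-one | CC(C)=CCc1c(O)c(CC=C(C)C)c2c(c1O)C(=O)C[C@@H](c1ccc(O)cc1)O2 | intermediate
8 | prenal, 3-methylbut-2-enal | CC(C)=CC=O | starting material
9 | phenylboronic acid | OB(O)c1ccccc1 | starting material
10 | benzodioxaborin adduct, (2S)-5,7-dihydroxy-6,8-bis(3-methylbut-2-enyl)-2-[4-(2-methylprop-1-enyl)-2-phenyl-4H-1,3,2-benzodioxaborin-6-yl]chroman-4-one (both epimers at the carbinol carbon) | CC(C)=CCc1c(O)c(CC=C(C)C)c2c(c1O)C(=O)C[C@@H](c1ccc3OB(c4ccccc4)OC(C=C(C)C)c3c1)O2 | intermediate (not isolated)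
11 | ortho-quinone methide, (2S)-5,7-dihydroxy-6,8-bis(3-methylbut-2-enyl)-2-[3-(3-methylbut-2-enylidene)-4-oxocyclohexa-1,5-dien-1-yl]chroman-4-one, side chain syn to the C=O | CC(C)=CCc1c(O)c(CC=C(C)C)c2c(c1O)C(=O)C[C@@H](C1=C/C(=C/C=C(C)C)C(=O)C=C1)O2 | intermediate (not isolated)
12 | (2S)-2-(2,2-dimethyl-2H-chromen-6-yl)-5,7-dihydroxy-6,8-bis(3-methylbut-2-enyl)chroman-4-one | CC(C)=CCc1c(O)c(CC=C(C)C)c2c(c1O)C(=O)C[C@@H](c1ccc3c(c1)C=CC(C)(C)O3)O2 | target

Total step count: 4
Longest linear sequence: 4 steps (1 → 2 → 3 → 7 → 12)

**Steps most likely to fail**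

1. Step 3. The process risk is poor control over the degree and site of alkylation (stopping at mono-alkylation, O- instead of C-alkylation, attack on ring B) and acid-induced cyclisation of a prenyl group onto a neighbouring hydroxyl. The fallback sets out from 3 and returns at 7, placing each prenyl group by O-alkylation and sigmatropic shift instead of electrophilic substitution. Tsuji–Trost O-alkylation of the most acidic 7-OH with tert-butyl 2-methylbut-3-en-2-yl carbonate (Pd(PPh3)4 cat., THF, 0 °C, one equivalent) should give (2S)-7-O-(1,1-dimethylallyl)naringenin F1. Its aromatic Claisen rearrangement (toluene, 110 °C, or cat. Eu(fod)3, CHCl3, 50 °C) should give 6 and/or 5, now isolated. A second etherification under the same conditions should give (2S)-7-O-(1,1-dimethylallyl)-8-prenylnaringenin F2 and/or (2S)-7-O-(1,1-dimethylallyl)-6-prenylnaringenin F3. A second Claisen rearrangement into the one remaining ortho position should give 7 from either isomer.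

2. Step 4. The process risk is slow C–C bond formation on a phenol that is not activated, so that prolonged reflux erodes the configuration at C2 or cyclises prenyl groups onto the A-ring hydroxyls. The fallback sets out from 7 and returns at 11, and hence 12. Copper-catalysed O-alkylation of the unhindered 4'-OH with 3-chloro-3-methylbut-1-yne (CuCl2 cat., DBU, MeCN, 0 °C) should be favoured because the 7-OH is flanked by two prenyl groups and the 5-OH is chelated; it gives (2S)-6,8-diprenylnaringenin 4'-O-(2-methylbut-3-yn-2-yl) ether F4. Heating (xylene, 140 °C) should trigger the aromatic propargyl Claisen rearrangement to the allenyl cyclohexadienone F5. Enolisation gives the ortho-allenylphenol F6, and a 1,5-hydrogen shift gives the same ortho-quinone methide 11, which closes to 12. The enantiomeric purity would have to be checked after the base step.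

3. Step 2. The process risk is uncatalysed background cyclisation of 2 in the buffer, together with carry-over of unopened racemic 1 from step 1, which lowers the enantiomeric purity; the low solubility of 2 also limits throughput. The fallback sets out from 1 and returns at 3, replacing the enzymatic closure by a physical separation. Preparative chromatography of 1 on a polysaccharide chiral stationary phase (amylose tris(3,5-dimethylphenylcarbamate), SFC, CO2/MeOH) should give 3 directly. The unwanted (2R)-naringenin F7 is racemised with weak base and re-injected.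

**Further compounds**
F1 | step 3 | (2S)-5-hydroxy-2-(4-hydroxyphenyl)-7-(2-methylbut-3-en-2-yloxy)chroman-4-one | O=C1C[C@@H](c2ccc(O)cc2)Oc2cc(OC(C)(C)C=C)cc(O)c12
F2 | step 3 | (2S)-5-hydroxy-2-(4-hydroxyphenyl)-7-(2-methylbut-3-en-2-yloxy)-8-(3-methylbut-2-enyl)chroman-4-one | O=C1C[C@@H](c2ccc(O)cc2)Oc2c(CC=C(C)C)c(OC(C)(C)C=C)cc(O)c12
F3 | step 3 | (2S)-5-hydroxy-2-(4-hydroxyphenyl)-7-(2-methylbut-3-en-2-yloxy)-6-(3-methylbut-2-enyl)chroman-4-one | O=C1C[C@@H](c2ccc(O)cc2)Oc2cc(OC(C)(C)C=C)c(CC=C(C)C)c(O)c12
F4 | step 4 | (2S)-5,7-dihydroxy-6,8-bis(3-methylbut-2-enyl)-2-[4-(2-methylbut-3-yn-2-yloxy)phenyl]chroman-4-one | CC(C)=CCc1c(O)c(CC=C(C)C)c2c(c1O)C(=O)C[C@@H](c1ccc(OC(C)(C)C#C)cc1)O2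
F5 | step 4 | (2S)-5,7-dihydroxy-6,8-bis(3-methylbut-2-enyl)-2-[3-(3-methylbuta-1,2-dienyl)-4-oxocyclohexa-1,5-dien-1-yl]chroman-4-one | CC(C)=CCc1c(O)c(CC=C(C)C)c2c(c1O)C(=O)C[C@@H](C1=CC(C=C=C(C)C)C(=O)C=C1)O2
F6 | step 4 | (2S)-5,7-dihydroxy-2-[4-hydroxy-3-(3-methylbuta-1,2-dienyl)phenyl]-6,8-bis(3-methylbut-2-enyl)chroman-4-one | CC(C)=CCc1c(O)c(CC=C(C)C)c2c(c1O)C(=O)C[C@@H](c1ccc(O)c(C=C=C(C)C)c1)O2
F7 | step 2 | (2R)-naringenin, (2R)-5,7-dihydroxy-2-(4-hydroxyphenyl)chroman-4-one | O=C1C[C@H](c2ccc(O)cc2)Oc2cc(O)cc(O)c12
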